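Hold two balances: L lost reappears as G, Q or Z, and X lost reappears as Z, so Z stops at 10.0% of the L charged.

- elm: L 0.25 M; E 0.75 M; X 0.025 M; D 5 mM; the very flask that is asked about, followed so far
- flask: L 0.25 M; E 0.750 M; X 0.0250 M; D 5.0 mM

elm run (percent of the L charged)

| time / d | Q / % | L / % |
|---|---|---|
| 0.125 | 0 | 73 |
| 0.333 | 6 | 53 |
| 0.625 | 8 | 36 |
| 1.04 | 15 | 23 |
| 1.67 | 30 | 13 |
| 2.08 | 34 | 8 |
| 2.50 | 39 | 8 |

(scatter of a reading: 2 percentage points)

- on the list of suspects stand: L + D -> D + G; L + X -> Z; E + D + G -> D + Q; E + D -> J
- no earlier run changes the charge of D; that part of a forecast is a guess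
- no earlier run changes the charge of E; that part of a forecast is a guess

- factor on the rate of making Q when 5.0% of the L are converted if E is charged twice over
- factor on the rate when 5.0% of the L are converted if D is charged at 50 mM instead

Draw the L curve of this flask. The readings drop 27.0% by 0.125 d, then between 0.333 d and 0.625 d they fall at

kL = 1.32 /d

That slope accounts for 15.3% by the first reading. The remaining 12 percentage points fills the Z ceiling within the scatter, so put the knee before that reading. Take 2.3 lifetimes of X to have passed by then:

kX = 18.4 /d

Past the knee, the Q readings of this flask pass the L readings between 1.04 d and 1.67 d.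

Now compare the two drains on L at one moment. The branch ratio b (selectivity factor) is the rate of L into G over the rate of L into Z, and it goes as [D]/[X]. At the start of this flask:

b = kL[L]/(kX[X]) = 0.720

Then b drifts upward as [X] falls, so take it halfway through the X lost, holding [D] at its charge. Up to 5.0% conversion:

this flask: Z = 2.91%, b = 0.842, G = 2.29%

50 mM D: b = 7.20, Z = 0.610%, b = 7.43, G = 4.41%

The rate of Q goes as [E][D][G], and with [D] held at its charge E does not enter b, so I reckon 2 for dbl and 19.3 for ratio. The forecast gives 1.97 and 19, holding that “The side reaction is faster than catalysis at the start”.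

The flask gives 1.96 and 16.5.

    L + D → D + G (k = 0.220 /M/min)
    L + X → Z (k = 0.0390 /M/min)
    E + D + G → D + Q (k = 0.140 /M²/min)
    E + D → J (k = 4.80 × 10⁻⁴ /M/min)

With these constants this flask starts at b = 1.13, and by 0.600 d, with D at 73.6% and X at 0.593%, b has risen to 140. The flask with 50 mM D starts at b = 11.3, and the same halfway reckoning up to 5.0% conversion gives G = 4.60% against 2.81% in this flask, a reckoned rate factor of 16.4.

The runs come from a simulation for an exercise; scatter was added.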